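Ring B is disconnected at C1'–C2' and C5'–C6', which leads back to 3,5-dibromo-2-pyrone and the ethynyl ether of guaiacol. What is exploited is the substitution pattern of ring B: C2' (Br), C3' (H), C4' (Br) and C5' (H) correspond one-to-one to C3–C6 of the pyrone, and the oxygen on C1' arrives on the alkyne. A single thermal [4+2] cycloaddition with loss of CO2 therefore builds ring B, both of its bromines and the diaryl ether link at once. The alkyne partner, 1-(ethynyloxy)-2-methoxybenzene, is kept free of halogen so that it survives n-BuLi; ring A is brominated at C4, C5 and C6 afterwards.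

Key step: step 4

Remark: ring A is numbered C1 (OH), C2 (ether oxygen), C3 (H), C4–C6 (Br); ring B is C1' (ether oxygen), C2' and C4' (Br). Ynol ether 7 is assumed to be handled only as a cold solution and used within hours of its preparation.

Step 1
Reactants: 1 guaiacol (2-methoxyphenol); 2 trichloroethylene
Product: 4 (E)-1-[(1,2-dichloroethenyl)oxy]-2-methoxybenzene, via dichloroacetylene 3 (not isolated)
Conditions: K2CO3 (1.5 equiv), 2 (1.5 equiv), DMF, 70 °C
Reagents that add atoms: none
Why: Base-induced loss of HCl from 2 gives dichloroacetylene 3 in the flask, and anti addition of the phenoxide of 1 across it (the elimination–addition synthesis of 1,2-dichlorovinyl ethers) should give the E ether, whose geometry is erased in the next step.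

Step 2
Reactants: 4 (E)-1-[(1,2-dichloroethenyl)oxy]-2-methoxybenzene
Product: 7 1-(ethynyloxy)-2-methoxybenzene, via chloroethynyl ether 5 (not isolated), via lithium acetylide 6 (not isolated)
Conditions: n-BuLi (2.5 equiv), THF, −78 → −40 °C; then H2O, −78 → 0 °C; kept as a cold PhMe solution
Reagents that add atoms: none
Why: The first equivalent of n-BuLi brings about β-elimination of HCl to chloroalkyne 5 and the second a chlorine–lithium exchange to acetylide 6, which is protonated cold (the standard dichlorovinyl ether route to ynol ethers), and since ring A bears no halogen nothing else should compete for the organolithium.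

Step 3
Reactants: 8 coumalic acid (2-oxo-2H-pyran-5-carboxylic acid)
Product: 10 3,5-dibromo-2H-pyran-2-one, via 5-bromo-2H-pyran-2-one 9 (not isolated)
Conditions: NBS (2.5 equiv), LiOAc (cat.), MeCN–H2O, rt
Reagents that add atoms: N-bromosuccinimide, O=C1CCC(=O)N1Br
Why: Hunsdiecker-type bromodecarboxylation of the carboxylate with NBS should give bromopyrone 9, which a second equivalent of NBS brominates at the nucleophilic C3, a known one-pot preparation of this pyrone.

Step 4
Reactants: 10 3,5-dibromo-2H-pyran-2-one; 7 1-(ethynyloxy)-2-methoxybenzene
Product: 12 2,4-dibromo-1-(2-methoxyphenoxy)benzene, via bridged bicyclic lactone 11 (not isolated)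
Conditions: 7 (1.5 equiv), PhMe, 90 °C, sealed vessel
Reagents that add atoms: none
Why: The electron-poor diene of 10 (C3 to C6) and the electron-rich triple bond of 7 should combine in a concerted, asynchronous inverse-demand [4+2] cycloaddition to the bridged lactone 11, which expels CO2 by a retro-[4+2] step at the same temperature and is thereby aromatic without any oxidant. The closest known chemistry is the cycloaddition of 3,5-dibromo-2-pyrone with enol ethers and the pyrone–alkyne (including ynamine) route to benzenes with loss of CO2. Ring B is closed by intermolecular cycloaddition, four carbons coming from the pyrone and two from the alkyne, the C1'–C2' and C5'–C6' bonds being formed together. No stereocenter remains, since the two bridgehead centers of 11 vanish on aromatization. One regiochemistry is required: the terminal alkyne carbon, which carries the larger HOMO coefficient, must bond to pyrone C6, the δ-position of the unsaturated lactone and its more electrophilic diene terminus, so that the oxygen-bearing carbon ends up next to the C3 bromine; this is the same polarity match that places alkoxy groups at C5 of the enol ether adducts of this pyrone, and the opposite mode would lead to the 3,5-dibromophenyl ether.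

Step 5
Reactants: 12 2,4-dibromo-1-(2-methoxyphenoxy)benzene
Product: 14 1,2-dibromo-4-(2,4-dibromophenoxy)-5-methoxybenzene, via ring A monobromide 13 (not isolated)
Conditions: Br2 (2.1 equiv), AcOH, rt
Reagents that add atoms: bromine, BrBr
Why: Electrophilic aromatic bromination should enter ring A first para to OMe (C4, monobromide 13) and then para to the aryloxy oxygen (C5), because C6 is meta to both the new bromine and the aryloxy group and ring B is deactivated by its two bromines, in analogy to the conversion of veratrole into its 4,5-dibromide.

Step 6
Reactants: 14 1,2-dibromo-4-(2,4-dibromophenoxy)-5-methoxybenzene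
Product: 16 4,5-dibromo-2-(2,4-dibromophenoxy)phenol, via aryloxydibromoborane 15 (not isolated)
Conditions: BBr3 (1.5 equiv), CH2Cl2, −78 °C → rt; then H2O
Reagents that add atoms: none
Why: Lewis acid-mediated methyl ether cleavage, in which BBr3 binds the methoxy oxygen and bromide attacks the methyl group in an SN2 step to give borane 15 that is hydrolysed on work-up, should leave the diaryl ether and the aryl bromides untouched.

Step 7
Reactants: 16 4,5-dibromo-2-(2,4-dibromophenoxy)phenol
Product: 17 2,3,4-tribromo-6-(2,4-dibromophenoxy)phenol (target)
Conditions: Br2 (1.05 equiv), CH2Cl2–AcOH, 0 °C → rt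
Reagents that add atoms: bromine, BrBr
Why: Hydroxyl-directed electrophilic aromatic bromination should go to C6, the only free position ortho or para to the OH group (C2 and C4 are occupied), whereas C3 and ring B have no comparable activation.

Compound list
1 | guaiacol (2-methoxyphenol) | COc1ccccc1O | starting material
2 | trichloroethylene | ClC=C(Cl)Cl | starting material
3 | dichloroacetylene | ClC#CCl | intermediate (not isolated)
4 | (E)-1-[(1,2-dichloroethenyl)oxy]-2-methoxybenzene | COc1ccccc1O/C(Cl)=C\Cl | intermediate
5 | 1-[(chloroethynyl)oxy]-2-methoxybenzene | COc1ccccc1OC#CCl | intermediate (not isolated)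
6 | lithium [(2-methoxyphenoxy)ethynyl]ide | [Li]C#COc1ccccc1OC | intermediate (not isolated)
7 | 1-(ethynyloxy)-2-methoxybenzene | C#COc1ccccc1OC | intermediate
8 | coumalic acid (2-oxo-2H-pyran-5-carboxylic acid) | OC(=O)c1ccc(=O)oc1 | starting material
9 | 5-bromo-2H-pyran-2-one | O=c1ccc(Br)co1 | intermediate (not isolated)
10 | 3,5-dibromo-2H-pyran-2-one | O=c1occ(Br)cc1Br | intermediate
11 | 4,7-dibromo-5-(2-methoxyphenoxy)-2-oxabicyclo[2.2.2]octa-5,7-dien-3-one (racemic, relative configuration fixed by the bridge) | O=C1OC2C=C(Oc3ccccc3OC)C1(Br)C=C2Br | intermediate (not isolated)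
12 | 2,4-dibromo-1-(2-methoxyphenoxy)benzene | COc1ccccc1Oc1ccc(Br)cc1Br | intermediate
13 | 4-bromo-2-(2,4-dibromophenoxy)-1-methoxybenzene | COc1ccc(Br)cc1Oc1ccc(Br)cc1Br | intermediate (not isolated)
14 | 1,2-dibromo-4-(2,4-dibromophenoxy)-5-methoxybenzene | COc1cc(Br)c(Br)cc1Oc1ccc(Br)cc1Br | intermediate
15 | dibromo[4,5-dibromo-2-(2,4-dibromophenoxy)phenoxy]borane | BrB(Br)Oc1cc(Br)c(Br)cc1Oc1ccc(Br)cc1Br | intermediate (not isolated)
16 | 4,5-dibromo-2-(2,4-dibromophenoxy)phenol | Oc1cc(Br)c(Br)cc1Oc1ccc(Br)cc1Br | intermediate
17 | 2,3,4-tribromo-6-(2,4-dibromophenoxy)phenol | Oc1c(Oc2ccc(Br)cc2Br)cc(Br)c(Br)c1Br | target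

Total step count: 7
Longest linear sequence: 6 steps (steps 1, 2, 4, 5, 6, 7); the pyrone branch adds step 3.

Steps most likely to fail

1. Step 4. The ynol ether may oligomerise or be hydrated faster than it adds to the pyrone, or the cycloaddition may take the opposite orientation and, after loss of CO2, place the bromines at C3' and C5'. The fallback sets out from guaiacol 1 and replaces the cycloaddition by an aryl–oxygen coupling. Guaiacol 1 would be O-arylated with bis(2,4-dibromophenyl)iodonium chloride F1 in aqueous NaOH/dioxane at reflux, the established diaryliodonium route to brominated diphenyl ethers. F1 would be prepared from 1,3-dibromobenzene and iodyl sulfate, (IO)2SO4, in H2SO4 and precipitated with chloride. The fallback comes back to the route at 12.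

2. Step 2. The terminal ynol ether may be lost by hydration to the aryl acetate or by oligomerisation during quench, concentration and purification. The fallback sets out from 4 and uses a silyl-capped alkyne as a storable form. After the n-BuLi treatment, acetylide 6 would be trapped in the flask with Me3SiCl to give [(2-methoxyphenoxy)ethynyl]trimethylsilane F2, which should tolerate chromatography and storage. Just before the cycloaddition, K2CO3 (cat.) in MeOH at 0 °C would release the terminal alkyne, which is extracted into cold toluene and used at once. The fallback comes back to the route at 7.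

3. Step 5. The second bromination may be incompletely regioselective (attack ortho to the methoxy group at C6) or may run on to a tribromide, giving isomers that are hard to separate. The fallback sets out from 12 and changes the order in which ring A is filled, so that C5 is brominated while the C1 oxygen is switched off and the free phenol then directs the last two bromines to its own para and ortho positions.
   - BBr3 in CH2Cl2 would give 2-(2,4-dibromophenoxy)phenol F3.
   - MsCl/Et3N would give 2-(2,4-dibromophenoxy)phenyl methanesulfonate F4.
   - Br2 with a little FeBr3 in CH2Cl2 should brominate para to the only remaining donor, the aryloxy oxygen, to give 5-bromo-2-(2,4-dibromophenoxy)phenyl methanesulfonate F5.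
   - NaOH in aqueous MeOH at reflux would free 5-bromo-2-(2,4-dibromophenoxy)phenol F6.
   - Br2 (2 equiv) in AcOH should then enter C4 and C6 together.
   
   The fallback comes back to the route at 17.

Further compounds
F1 | step 4 | bis(2,4-dibromophenyl)iodonium chloride | [Cl-].Brc1ccc([I+]c2ccc(Br)cc2Br)c(Br)c1
F2 | step 2 | [(2-methoxyphenoxy)ethynyl]trimethylsilane | COc1ccccc1OC#C[Si](C)(C)C
F3 | step 5 | 2-(2,4-dibromophenoxy)phenol | Oc1ccccc1Oc1ccc(Br)cc1Br
F4 | step 5 | 2-(2,4-dibromophenoxy)phenyl methanesulfonate | CS(=O)(=O)Oc1ccccc1Oc1ccc(Br)cc1Br
F5 | step 5 | 5-bromo-2-(2,4-dibromophenoxy)phenyl methanesulfonate | CS(=O)(=O)Oc1cc(Br)ccc1Oc1ccc(Br)cc1Br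
F6 | step 5 | 5-bromo-2-(2,4-dibromophenoxy)phenol | Oc1cc(Br)ccc1Oc1ccc(Br)cc1Br
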